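**Retrosynthetic overview**
1. N–OMe comes from O-methylation of the 1-hydroxy-4-pyridone, which comes from hydrogenolysis of a 4-benzyloxypyridine N-oxide (mCPBA on the O-benzylated NH-pyridone).
2. The pyridone ring is formed last, from a 1,3,5-triketone and NH3; the triketone comes from double oxidation of an aldol-derived 1,3-diol.
3. Key C–C bond (C4–C4a): intermolecular aldol of the regiodefined lithium enolate of (R)-3-octylcyclohexanone with a four-carbon α-methoxy aldehyde.
4. The enolate is stored as its TMS enol ether, made by copper-catalysed asymmetric conjugate addition of dioctylzinc to cyclohexenone (the carbocycle is bought; C5 is set here).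
5. The aldehyde comes from methyl methoxyacetate and (benzyloxy)acetaldehyde by aldol addition, silylation and DIBAL reduction.

Assumption: the phosphoramidite ligand shows the same sense of induction as with diethylzinc and cyclohexenone ((S,R,R)-ligand gives the (S)-3-alkyl ketone), so the (R,S,S)-ligand is used for 3R; the target's C5 is R, and ee is checked by chiral GC after hydrolysis of an aliquot.

**Route**

Step 1
Reactants: 1 octylmagnesium bromide (2.0 equiv in all)
Product: 2 di-n-octylzinc
Conditions: ZnCl2 (1.0 equiv per 2.0 equiv of 1), Et2O, 0 °C → rt; then 1,4-dioxane, filter under Ar, titrate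
Reagents that add atoms: zinc dichloride, Cl[Zn]Cl; octylmagnesium bromide (second equivalent), CCCCCCCC[Mg]Br
Why: Two equivalents of the Grignard reagent each transfer their octyl group to one zinc centre (transmetalation), and dioxane precipitates the magnesium halide, giving the salt-free dialkylzinc that the asymmetric conjugate addition needs.

Step 2
Reactants: 3 cyclohex-2-en-1-one; 2 di-n-octylzinc (1.2 equiv)
Product: 5 trimethyl{[(3R)-3-octylcyclohex-1-en-1-yl]oxy}silane, via zinc enolate 4 (not isolated)
Conditions: Cu(OTf)2 (2 mol%), (R,S,S)-phosphoramidite ligand [O,O'-(R)-1,1'-binaphthyl-2,2'-diyl N,N-bis((S)-1-phenylethyl)phosphoramidite] (4 mol%), toluene, −30 °C; then Me3SiOTf (1.3 equiv), −30 → 0 °C; Et3N, pentane, cold NaHCO3 wash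
Reagents that add atoms: trimethylsilyl trifluoromethanesulfonate, C[Si](C)(C)OS(=O)(=O)C(F)(F)F
Why: Copper-catalysed asymmetric conjugate addition under ligand control delivers one octyl group to one enantioface of the enone (setting C3 as R, the future C5), and O-silylation of the zinc enolate locks the enolate double bond between C1 and C2.

Step 3
Reactants: 6 methyl methoxyacetate; 7 (benzyloxy)acetaldehyde
Product: 9 methyl 4-(benzyloxy)-3-hydroxy-2-methoxybutanoate (racemic syn/anti mixture), via lithium ester enolate 8 (not isolated)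
Conditions: LiN(i-Pr)2, THF, −78 °C; then 7, −78 °C; AcOH quench
Reagents that add atoms: none
Why: Kinetic lithium enolate aldol addition of an α-alkoxy ester to an aldehyde is fast at −78 °C, and the two new stereocentres need no control because both carbons become sp2 later.

Step 4
Reactants: 9 methyl 4-(benzyloxy)-3-hydroxy-2-methoxybutanoate
Product: 10 methyl 4-(benzyloxy)-2-methoxy-3-[(triethylsilyl)oxy]butanoate
Conditions: Et3SiCl, imidazole, DMF, 0 °C → rt
Reagents that add atoms: chlorotriethylsilane, CC[Si](Cl)(CC)CC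
Why: Standard silyl ether protection of the secondary alcohol prevents it from quenching the enolate in the key step and is later removed under mild buffered fluoride conditions.

Step 5
Reactants: 10 methyl 4-(benzyloxy)-2-methoxy-3-[(triethylsilyl)oxy]butanoate
Product: 11 4-(benzyloxy)-2-methoxy-3-[(triethylsilyl)oxy]butanal
Conditions: i-Bu2AlH (1.1 equiv), CH2Cl2, −78 °C; MeOH, aq. KNaC4H4O6 (potassium sodium tartrate); used crude
Reagents that add atoms: none
Why: Partial reduction of the ester stops at the aldehyde because the α-methoxy group chelates and stabilises the tetrahedral aluminium hemiacetal at −78 °C.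

Step 6
Reactants: 5 trimethyl{[(3R)-3-octylcyclohex-1-en-1-yl]oxy}silane; 11 4-(benzyloxy)-2-methoxy-3-[(triethylsilyl)oxy]butanal (1.2 equiv)
Product: 13 (3R)-2-{4-(benzyloxy)-1-hydroxy-2-methoxy-3-[(triethylsilyl)oxy]butyl}-3-octylcyclohexan-1-one (mainly 2,3-trans as a mixture of side-chain epimers), via lithium enolate 12 (not isolated)
Conditions: MeLi (1.0 equiv), THF, 0 °C → rt, 45 min; −78 °C, then 11, 30 min; AcOH, −78 °C
Reagents that add atoms: none
Why: Si–O cleavage by MeLi regenerates the lithium enolate regiospecifically and a kinetic intermolecular aldol addition at −78 °C forms the C4–C4a bond at C2 of the ring, leaving the C3 stereocentre untouched while all new stereocentres are later erased.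

Step 7
Reactants: 13 the aldol adduct
Product: 14 (3R)-2-[4-(benzyloxy)-1,3-dihydroxy-2-methoxybutyl]-3-octylcyclohexan-1-one
Conditions: HF·pyridine, pyridine, THF, 0 °C → rt
Reagents that add atoms: none
Why: Buffered fluoride desilylation removes the triethylsilyl ether without retro-aldol or dehydration of the β-hydroxy ketone and leaves the benzyl and methyl ethers intact.

Step 8
Reactants: 14 the diol
Product: 15 (3R)-2-[4-(benzyloxy)-2-methoxy-3-oxobutanoyl]-3-octylcyclohexan-1-one (enol tautomers)
Conditions: Dess–Martin periodinane (3 equiv), CH2Cl2, 0 °C → rt; Na2S2O3/NaHCO3 work-up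
Reagents that add atoms: none
Why: Double Dess–Martin oxidation of both secondary carbinols gives the 1,3,5-triketone as in γ-pyrone polyketide syntheses, and C3 of the ring cannot epimerise because it is not α to a carbonyl.

Step 9
Reactants: 15 the triketone
Product: 16 (5R)-2-[(benzyloxy)methyl]-3-methoxy-5-octyl-5,6,7,8-tetrahydroquinolin-4(1H)-one
Conditions: NH3 (7 M in MeOH), sealed tube, 60 °C
Reagents that add atoms: ammonia, N
Why: Cyclocondensation of a 1,3,5-triketone (or any pyranone formed from it) with ammonia gives the aromatic 4-pyridone by double enamine formation and loss of two waters, with only one possible ring.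

Step 10
Reactants: 16 the NH-pyridone
Product: 17 (5R)-4-(benzyloxy)-2-[(benzyloxy)methyl]-3-methoxy-5-octyl-5,6,7,8-tetrahydroquinoline
Conditions: BnBr, Ag2CO3, toluene, 80 °C, dark
Reagents that add atoms: benzyl bromide, BrCc1ccccc1
Why: Silver-salt alkylation of a pyridone goes on oxygen, helped here by the two substituents flanking nitrogen, and gives the 4-benzyloxypyridine (O-alkylation of an ambident pyridone).

Step 11
Reactants: 17 the 4-benzyloxypyridine
Product: 18 (5R)-4-(benzyloxy)-2-[(benzyloxy)methyl]-3-methoxy-5-octyl-5,6,7,8-tetrahydroquinoline 1-oxide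
Conditions: mCPBA (1.3 equiv), CH2Cl2, 0 °C → rt
Reagents that add atoms: 3-chloroperoxybenzoic acid, OOC(=O)c1cccc(Cl)c1
Why: Peracid N-oxidation of the electron-rich 4-alkoxypyridine is clean, and the ethers and the saturated ring are inert to mCPBA.

Step 12
Reactants: 18 the N-oxide
Product: 19 (5R)-1-hydroxy-2-(hydroxymethyl)-3-methoxy-5-octyl-5,6,7,8-tetrahydroquinolin-4(1H)-one
Conditions: H2 (1 atm), 10% Pd/C, MeOH, rt, stopped when both benzyl groups are gone
Reagents that add atoms: none
Why: Hydrogenolysis cleaves both O-benzyl bonds, and the 4-hydroxypyridine N-oxide formed tautomerises to the 1-hydroxy-4-pyridone, which resists N–O reduction better than the parent N-oxide.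

Step 13
Reactants: 19 the 1-hydroxy-4-pyridone
Product: 20 (5R)-2-(hydroxymethyl)-1,3-dimethoxy-5-octyl-5,6,7,8-tetrahydroquinolin-4(1H)-one (target)
Conditions: MeI (1.1 equiv), K2CO3, DMF, 0 °C → rt
Reagents that add atoms: iodomethane, CI
Why: K2CO3 deprotonates only the acidic N–OH and the resulting oxyanion is methylated on the nitrogen-bound oxygen to give the neutral N-methoxy pyridone, while the primary alcohol is not ionised (O-alkylation of an N-hydroxypyridone).

**Compound list**
1 | octylmagnesium bromide | CCCCCCCC[Mg]Br | starting material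
2 | di-n-octylzinc | CCCCCCCC[Zn]CCCCCCCC | intermediate
3 | cyclohex-2-en-1-one | O=C1C=CCCC1 | starting material
4 | octyl{[(3R)-3-octylcyclohex-1-en-1-yl]oxy}zinc (zinc enolate, not isolated) | CCCCCCCC[C@@H]1CCCC(O[Zn]CCCCCCCC)=C1 | intermediate
5 | trimethyl{[(3R)-3-octylcyclohex-1-en-1-yl]oxy}silane | CCCCCCCC[C@@H]1CCCC(O[Si](C)(C)C)=C1 | intermediate
6 | methyl methoxyacetate | COCC(=O)OC | starting material
7 | (benzyloxy)acetaldehyde | O=CCOCc1ccccc1 | starting material
8 | lithium 1,2-dimethoxyethen-1-olate (lithium ester enolate, not isolated) | COC=C(OC)O[Li] | intermediate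
9 | methyl 4-(benzyloxy)-3-hydroxy-2-methoxybutanoate (racemic syn/anti mixture) | COC(=O)C(OC)C(O)COCc1ccccc1 | intermediate
10 | methyl 4-(benzyloxy)-2-methoxy-3-[(triethylsilyl)oxy]butanoate (racemic diastereomer mixture) | COC(=O)C(OC)C(O[Si](CC)(CC)CC)COCc1ccccc1 | intermediate
11 | 4-(benzyloxy)-2-methoxy-3-[(triethylsilyl)oxy]butanal (racemic diastereomer mixture) | O=CC(OC)C(O[Si](CC)(CC)CC)COCc1ccccc1 | intermediate
12 | lithium (3R)-3-octylcyclohex-1-en-1-olate (lithium enolate, not isolated) | CCCCCCCC[C@@H]1CCCC(O[Li])=C1 | intermediate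
13 | (3R)-2-{4-(benzyloxy)-1-hydroxy-2-methoxy-3-[(triethylsilyl)oxy]butyl}-3-octylcyclohexan-1-one (3R fixed; other centres as mixture) | CCCCCCCC[C@@H]1CCCC(=O)C1C(O)C(OC)C(O[Si](CC)(CC)CC)COCc1ccccc1 | intermediate
14 | (3R)-2-[4-(benzyloxy)-1,3-dihydroxy-2-methoxybutyl]-3-octylcyclohexan-1-one (3R fixed; other centres as mixture) | CCCCCCCC[C@@H]1CCCC(=O)C1C(O)C(OC)C(O)COCc1ccccc1 | intermediate
15 | (3R)-2-[4-(benzyloxy)-2-methoxy-3-oxobutanoyl]-3-octylcyclohexan-1-one (enol tautomers) | CCCCCCCC[C@@H]1CCCC(=O)C1C(=O)C(OC)C(=O)COCc1ccccc1 | intermediate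
16 | (5R)-2-[(benzyloxy)methyl]-3-methoxy-5-octyl-5,6,7,8-tetrahydroquinolin-4(1H)-one | CCCCCCCC[C@@H]1CCCc2[nH]c(COCc3ccccc3)c(OC)c(=O)c12 | intermediate
17 | (5R)-4-(benzyloxy)-2-[(benzyloxy)methyl]-3-methoxy-5-octyl-5,6,7,8-tetrahydroquinoline | CCCCCCCC[C@@H]1CCCc2nc(COCc3ccccc3)c(OC)c(OCc3ccccc3)c12 | intermediate
18 | (5R)-4-(benzyloxy)-2-[(benzyloxy)methyl]-3-methoxy-5-octyl-5,6,7,8-tetrahydroquinoline 1-oxide | CCCCCCCC[C@@H]1CCCc2c1c(OCc3ccccc3)c(OC)c(COCc4ccccc4)[n+]2[O-] | intermediate
19 | (5R)-1-hydroxy-2-(hydroxymethyl)-3-methoxy-5-octyl-5,6,7,8-tetrahydroquinolin-4(1H)-one | CCCCCCCC[C@@H]1CCCc2c1c(=O)c(OC)c(CO)n2O | intermediate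
20 | (5R)-2-(hydroxymethyl)-1,3-dimethoxy-5-octyl-5,6,7,8-tetrahydroquinolin-4(1H)-one | CCCCCCCC[C@@H]1CCCc2c1c(=O)c(OC)c(CO)n2OC | target

**Totals**
Total step count: 13. Longest linear sequence: 11 steps (steps 3–13, from 6 and 7); the other branch (steps 1, 2, 6–13) is 10 steps.

**Three steps most likely to fail**

Step 2 (enantioselectivity with a home-made dialkylzinc and silyl trapping of the zinc enolate). The fallback drops the zinc reagent and sets out from 3 and 1. Copper-catalysed asymmetric conjugate addition of the Grignard reagent itself (CuBr·SMe2 5 mol%, the TaniaPhos-type ferrocenyl diphosphine antipode that gives 3R, t-BuOMe, −60 °C) gives bromo{[(3R)-3-octylcyclohex-1-en-1-yl]oxy}magnesium F1. This is silylated in the same flask (Me3SiCl, Et3N, DMPU) and comes back to the route at 5.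

Step 6 (a basic, hindered enolate with an enolisable, β-silyloxy aldehyde; risk of aldehyde elimination or retro-aldol). The fallback replaces the aldol by a Claisen-type C-acylation one oxidation level higher; it sets out from 10 and 5 and comes back at 15. Ester 10 is converted with MeNH(OMe)·HCl and i-PrMgCl (THF, −20 °C) into 4-(benzyloxy)-N,2-dimethoxy-N-methyl-3-[(triethylsilyl)oxy]butanamide F2. Lithium enolate 12 (from 5 and MeLi as in step 6) adds to F2 at −78 → 0 °C; the chelated tetrahedral adduct collapses only on quench, so no second equivalent of enolate is lost to proton transfer. This gives (3R)-2-{4-(benzyloxy)-2-methoxy-3-[(triethylsilyl)oxy]butanoyl}-3-octylcyclohexan-1-one F3. HF·pyridine then gives (3R)-2-[4-(benzyloxy)-3-hydroxy-2-methoxybutanoyl]-3-octylcyclohexan-1-one F4, and Dess–Martin oxidation of the one remaining carbinol returns to 15.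

Step 13 (ambident N-hydroxypyridone anion; methylation on the C4 oxygen would give the 4-methoxypyridine N-oxide; the same fallback also bypasses the step 12 hydrogenolysis in the presence of an N–O bond). The fallback lets the amine carry the N-methoxy group; it sets out from 15 and comes back at 20. Cyclodehydration of 15 (CF3CO2H, CH2Cl2, rt) gives (5R)-2-[(benzyloxy)methyl]-3-methoxy-5-octyl-5,6,7,8-tetrahydro-4H-chromen-4-one F5. Hydrogenolysis (H2, 10% Pd/C, EtOAc) gives (5R)-2-(hydroxymethyl)-3-methoxy-5-octyl-5,6,7,8-tetrahydro-4H-chromen-4-one F6. Ring transformation of this pyranone with MeONH2·HCl (pyridine, EtOH, 90 °C, sealed) by addition, ring opening and recyclisation gives 20 directly, with no alkylation step. The reactivity of a fully substituted pyranone toward methoxyamine is the uncertain point of this fallback.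

**Further compounds**
F1 | step 2 | bromo{[(3R)-3-octylcyclohex-1-en-1-yl]oxy}magnesium | CCCCCCCC[C@@H]1CCCC(O[Mg]Br)=C1
F2 | step 6 | 4-(benzyloxy)-N,2-dimethoxy-N-methyl-3-[(triethylsilyl)oxy]butanamide | CON(C)C(=O)C(OC)C(O[Si](CC)(CC)CC)COCc1ccccc1
F3 | step 6 | (3R)-2-{4-(benzyloxy)-2-methoxy-3-[(triethylsilyl)oxy]butanoyl}-3-octylcyclohexan-1-one | CCCCCCCC[C@@H]1CCCC(=O)C1C(=O)C(OC)C(O[Si](CC)(CC)CC)COCc1ccccc1
F4 | step 6 | (3R)-2-[4-(benzyloxy)-3-hydroxy-2-methoxybutanoyl]-3-octylcyclohexan-1-one | CCCCCCCC[C@@H]1CCCC(=O)C1C(=O)C(OC)C(O)COCc1ccccc1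
F5 | step 13 | (5R)-2-[(benzyloxy)methyl]-3-methoxy-5-octyl-5,6,7,8-tetrahydro-4H-chromen-4-one | CCCCCCCC[C@@H]1CCCc2oc(COCc3ccccc3)c(OC)c(=O)c12
F6 | step 13 | (5R)-2-(hydroxymethyl)-3-methoxy-5-octyl-5,6,7,8-tetrahydro-4H-chromen-4-one | CCCCCCCC[C@@H]1CCCc2oc(CO)c(OC)c(=O)c12
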